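**Strategy.** Everything rests on disconnecting the C2–C3 bond of the oxane ring, between the gem-dimethyl carbon on the ring oxygen and the bromine-bearing carbon. C2 is an acetone-level carbon: hung on the tertiary ether oxygen as an isopropenyl group, it becomes a tertiary α-oxy radical on hydrogen atom transfer and closes the ring 6-exo onto a nitrile carbon that becomes C3. One operation forms the hindered C2–C3 bond, completes the gem-dimethyl group and leaves C3 as a ketone. The precursor is an acyclic bromo isopropenyl ether nitrile built from (S)-linalool and acetonitrile; a Shi epoxide sets the two adjacent centres, and the ring bromide is set last by axial hydrogen transfer to an α-bromo radical.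

Key step: step 7

Assumption: (S)-(+)-linalool of high enantiomeric purity and the L-fructose-derived enantiomer of the Shi ketone are taken as commercial; the linalool carbinol centre is carried unchanged into the target.

Step 1
Reactants: 1 (S)-linalool
Product: 2 (2E,6S)-2,6-dimethylocta-2,7-diene-1,6-diol
Conditions: SeO2 (0.3 equiv), t-BuOOH, salicylic acid (cat.), CH2Cl2, 0 °C to rt
Reagents that add atoms: selenium dioxide (catalytic oxygen carrier), O=[Se]=O; tert-butyl hydroperoxide (terminal oxygen source), CC(C)(C)OO
Why: Riley allylic oxidation (ene reaction, then [2,3]-sigmatropic shift) should oxidise only the E-methyl group of the trisubstituted alkene, leaving the vinyl carbinol and its stereocentre untouched; no new stereocentre forms.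

Step 2
Reactants: 2 (2E,6S)-2,6-dimethylocta-2,7-diene-1,6-diol
Product: 4 {[(3S,6E)-8-bromo-3,7-dimethylocta-1,6-dien-3-yl]oxy}triethylsilane, via hydroxy bromide 3 (not isolated)
Conditions: CBr4, PPh3, CH2Cl2, −30 to 0 °C; then 2,6-lutidine, Et3SiOTf, −78 to 0 °C
Reagents that add atoms: carbon tetrabromide, BrC(Br)(Br)Br; triethylsilyl trifluoromethanesulfonate, CC[Si](CC)(CC)OS(=O)(=O)C(F)(F)F
Why: An Appel reaction should convert only the primary allylic alcohol, and silylation of the tertiary alcohol in the same flask masks it before any base can trigger SN2' ring closure onto the allylic bromide; no stereocentre is touched.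

Step 3
Reactants: 4 silyl-protected allylic bromide; 5 acetonitrile
Product: 6 (4E,8S)-4,8-dimethyl-8-[(triethylsilyl)oxy]deca-4,9-dienenitrile
Conditions: 5 (5 equiv), LiN(i-Pr)2, THF, −78 °C; then 4, −78 to −40 °C
Reagents that add atoms: none
Why: SN2 alkylation of lithiated acetonitrile (in excess to suppress double alkylation) by the primary allylic bromide should install the two-carbon nitrile arm whose carbon becomes ring C3, with the E-alkene and the carbinol centre unchanged.

Step 4
Reactants: 6 dienyl nitrile
Product: 7 3-[(2S,3S)-2-methyl-3-{(3S)-3-methyl-3-[(triethylsilyl)oxy]pent-4-en-1-yl}oxiran-2-yl]propanenitrile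
Conditions: L-fructose-derived Shi ketone (0.3 equiv), KHSO5 (as Oxone), K2CO3, Bu4NHSO4, MeCN–CH2(OMe)2–aq. Na2B4O7 (pH 10.5), 0 °C
Reagents that add atoms: potassium peroxymonosulfate, [K+].[O-]S(=O)(=O)OO
Why: Shi epoxidation (chiral dioxirane, spiro transition state) should epoxidise only the electron-rich trisubstituted alkene, and the L-fructose-derived ketone should give the (S,S)-epoxide under reagent control, so both new centres are set by the catalyst while the vinyl group and the nitrile are left alone.

Step 5
Reactants: 7 (S,S)-epoxide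
Product: 8 (4S,5R,8S)-5-bromo-4-hydroxy-4,8-dimethyl-8-[(triethylsilyl)oxy]dec-9-enenitrile
Conditions: Li2NiBr4 (2 equiv), THF, 0 °C to rt; pH 7 phosphate buffer
Reagents that add atoms: dilithium tetrabromonickelate, [Li+].[Li+].[Ni+2].[Br-].[Br-].[Br-].[Br-]
Why: SN2 opening of the epoxide by the soft bromide of Li2NiBr4 at the less substituted carbon should give the secondary bromide with inversion (S to R) and leave the tertiary C–O bond and its (S) configuration intact, i.e. the anti bromohydrin of the E-alkene.

Step 6
Reactants: 8 bromohydrin; 9 2-methoxypropene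
Product: 11 (4S,5R,8S)-5-bromo-4,8-dimethyl-4-(prop-1-en-2-yloxy)-8-[(triethylsilyl)oxy]dec-9-enenitrile, via mixed ketal 10 (not isolated)
Conditions: 9 (10 equiv), PPTS (cat.), CH2Cl2, 0 °C; evaporate excess 9; then i-Pr2NEt, Me3SiOTf, CH2Cl2, −20 to 0 °C
Reagents that add atoms: none
Why: Acid-catalysed addition of the tertiary alcohol to the enol ether gives the 2-methoxyprop-2-yl mixed ketal, and the silyl triflate/amine pair then ionises the less hindered methoxy group and removes a methyl proton from the oxocarbenium ion (ketal-to-enol-ether elimination), placing the acetone unit on the tertiary oxygen as an isopropenyl ether without touching a stereocentre.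

Step 7
Reactants: 11 bromo isopropenyl ether nitrile
Product: 13 (6S)-6-[(1R,4S)-1-bromo-4-hydroxy-4-methylhex-5-en-1-yl]-2,2,6-trimethyloxan-3-one, via ketimine 12 (not isolated)
Conditions: Fe(acac)3 (0.5 equiv), PhSiH3, EtOH–HOCH2CH2OH, 60 °C; then 5% aq. HF, MeCN, 0 °C to rt
Reagents that add atoms: water, O
Why: An iron hydride made from Fe(acac)3 and PhSiH3 transfers a hydrogen atom to the CH2 terminus of the electron-rich isopropenyl ether (Mukaiyama-type hydrogen atom transfer), the resulting tertiary α-oxy radical at the future C2 adds to the nitrile carbon and the iminyl radical is reduced to the N–H ketimine, which aqueous HF hydrolyses to the ketone while it also cleaves the silyl ether. The closest known reaction type is the hydrogen-atom-transfer-initiated reductive cyclisation of alkenyl nitriles to cyclic ketones, combined with the use of enol ethers as donor olefins in iron-mediated reductive olefin coupling. The oxane ring closes in the 6-exo-dig mode, helped by the fully substituted carbinol carbon in the tether and by the match of a nucleophilic α-oxy radical with the electrophilic nitrile. No stereocentre is created (C2 ends with two methyl groups, C3 as a carbonyl), the centres at C6 and in the side chain lie away from the radical and are retained, and C3 is set in step 9. The step needs hydrogen atom transfer to the 1,1-disubstituted enol ether ahead of the monosubstituted vinyl group, which its electron richness and the tertiary α-oxy radical it gives should secure, and cyclisation ahead of reduction or C–O fragmentation of that radical, which a low steady-state hydride concentration should favour; the secondary bromide is inert to these conditions.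

Step 8
Reactants: 13 hydroxy ketone
Product: 15 (3S,6R)-6-bromo-6-[(2S)-5,5-dibromo-2,6,6-trimethyloxan-2-yl]-3-methylhex-1-en-3-ol, via hydrazone 14 (not isolated)
Conditions: N2H4·H2O, EtOH, 60 °C; concentrate; then CuBr2 (6 equiv), Et3N, MeOH, 0 °C
Reagents that add atoms: copper dibromide, [Cu+2].[Br-].[Br-]
Why: Condensation gives the hydrazone, which divalent copper bromide should oxidise to the diazoalkane and brominate twice with loss of N2 (oxidative geminal dihalogenation of a ketone hydrazone), turning the carbonyl carbon into a CBr2 group without an ionic displacement at this neopentyl position; no stereocentre is formed.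

Step 9
Reactants: 15 geminal dibromide
Product: 16 (3S,6R)-6-bromo-6-[(2S,5R)-5-bromo-2,6,6-trimethyloxan-2-yl]-3-methylhex-1-en-3-ol (target)
Conditions: Bu3SnH (1.05 equiv), Et3B (cat.), air, toluene, −78 °C
Reagents that add atoms: none
Why: Radical chain monodebromination should act on the geminal dibromide well before the secondary bromide, and the α-bromo ring radical should take hydrogen from Bu3SnH on the axial face, anti to the axial methyl of the neighbouring gem-dimethyl carbon in the chair that keeps the side chain equatorial, which leaves bromine equatorial and trans to the side chain, the (5R) configuration, under substrate control.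

**Compound list**

1 | (S)-linalool, (3S)-3,7-dimethylocta-1,6-dien-3-ol | C=C[C@@](C)(O)CCC=C(C)C | starting material
2 | (2E,6S)-2,6-dimethylocta-2,7-diene-1,6-diol | C=C[C@@](C)(O)CC/C=C(\C)CO | intermediate
3 | (3S,6E)-8-bromo-3,7-dimethylocta-1,6-dien-3-ol | C=C[C@@](C)(O)CC/C=C(\C)CBr | intermediate
4 | {[(3S,6E)-8-bromo-3,7-dimethylocta-1,6-dien-3-yl]oxy}triethylsilane | C=C[C@@](C)(O[Si](CC)(CC)CC)CC/C=C(\C)CBr | intermediate
5 | acetonitrile | CC#N | starting material
6 | (4E,8S)-4,8-dimethyl-8-[(triethylsilyl)oxy]deca-4,9-dienenitrile | C=C[C@@](C)(O[Si](CC)(CC)CC)CC/C=C(\C)CCC#N | intermediate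
7 | 3-[(2S,3S)-2-methyl-3-{(3S)-3-methyl-3-[(triethylsilyl)oxy]pent-4-en-1-yl}oxiran-2-yl]propanenitrile | C=C[C@@](C)(O[Si](CC)(CC)CC)CC[C@@H]1O[C@@]1(C)CCC#N | intermediate
8 | (4S,5R,8S)-5-bromo-4-hydroxy-4,8-dimethyl-8-[(triethylsilyl)oxy]dec-9-enenitrile | C=C[C@@](C)(O[Si](CC)(CC)CC)CC[C@@H](Br)[C@](O)(C)CCC#N | intermediate
9 | 2-methoxypropene | COC(C)=C | starting material
10 | (4S,5R,8S)-5-bromo-4-[(2-methoxypropan-2-yl)oxy]-4,8-dimethyl-8-[(triethylsilyl)oxy]dec-9-enenitrile | C=C[C@@](C)(O[Si](CC)(CC)CC)CC[C@@H](Br)[C@](OC(C)(C)OC)(C)CCC#N | intermediate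
11 | (4S,5R,8S)-5-bromo-4,8-dimethyl-4-(prop-1-en-2-yloxy)-8-[(triethylsilyl)oxy]dec-9-enenitrile | C=C[C@@](C)(O[Si](CC)(CC)CC)CC[C@@H](Br)[C@](OC(C)=C)(C)CCC#N | intermediate
12 | (6S)-6-{(1R,4S)-1-bromo-4-methyl-4-[(triethylsilyl)oxy]hex-5-en-1-yl}-2,2,6-trimethyloxan-3-imine | C=C[C@@](C)(O[Si](CC)(CC)CC)CC[C@@H](Br)[C@]1(C)CCC(=N)C(C)(C)O1 | intermediate
13 | (6S)-6-[(1R,4S)-1-bromo-4-hydroxy-4-methylhex-5-en-1-yl]-2,2,6-trimethyloxan-3-one | C=C[C@@](C)(O)CC[C@@H](Br)[C@]1(C)CCC(=O)C(C)(C)O1 | intermediate
14 | hydrazone of 13, (3S,6R)-6-bromo-6-[(2S)-5-hydrazinylidene-2,6,6-trimethyloxan-2-yl]-3-methylhex-1-en-3-ol | C=C[C@@](C)(O)CC[C@@H](Br)[C@]1(C)CCC(=NN)C(C)(C)O1 | intermediate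
15 | (3S,6R)-6-bromo-6-[(2S)-5,5-dibromo-2,6,6-trimethyloxan-2-yl]-3-methylhex-1-en-3-ol | C=C[C@@](C)(O)CC[C@@H](Br)[C@]1(C)CCC(Br)(Br)C(C)(C)O1 | intermediate
16 | (3S,6R)-6-bromo-6-[(2S,5R)-5-bromo-2,6,6-trimethyloxan-2-yl]-3-methylhex-1-en-3-ol | C=C[C@@](C)(O)CC[C@@H](Br)[C@]1(C)CC[C@@H](Br)C(C)(C)O1 | target

Total step count: 9. Longest linear sequence: 9 steps (1 to 16).

**Steps most likely to fail**

First, step 7. The tertiary α-oxy radical may be reduced to the isopropyl ether, or lose acetone by C–O fragmentation, faster than it adds to the nitrile, whose radical addition is slow and reversible. The fallback changes the acceptor to an aldehyde. It sets out from 11: i-Bu2AlH (toluene, −78 °C, buffered Rochelle salt work-up) should give (4S,5R,8S)-5-bromo-4,8-dimethyl-4-(prop-1-en-2-yloxy)-8-[(triethylsilyl)oxy]dec-9-enal F1. The same Fe(acac)3/PhSiH3 conditions should close the ring onto the far more reactive C=O to give (6S)-6-{(1R,4S)-1-bromo-4-methyl-4-[(triethylsilyl)oxy]hex-5-en-1-yl}-2,2,6-trimethyloxan-3-ol F2 as either carbinol epimer. Dess–Martin periodinane (NaHCO3, CH2Cl2) should then give (6S)-6-{(1R,4S)-1-bromo-4-methyl-4-[(triethylsilyl)oxy]hex-5-en-1-yl}-2,2,6-trimethyloxan-3-one F3, and aqueous HF in MeCN brings the route back at 13.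

Second, step 8. The diazo compound formed from the hindered hydrazone may collapse by 1,2-hydrogen shift or azine formation instead of taking up two bromine atoms. The fallback reaches the same α-bromo radical from a vinyl bromide and not from a geminal dibromide. It sets out from 13: the hydrazone 14 treated with N-bromosuccinimide and 2-tert-butyl-1,1,3,3-tetramethylguanidine (Barton-type vinyl halide synthesis) should give (3S,6R)-6-bromo-6-[(2S)-5-bromo-2,6,6-trimethyl-3,6-dihydro-2H-pyran-2-yl]-3-methylhex-1-en-3-ol F4. Hydrogen-atom-transfer hydrogenation (Mn(dpm)3, PhSiH3, t-BuOOH, i-PrOH, stopped short of full conversion to spare the vinyl group) should then form the ring radical and, by the same axial hydrogen transfer, come back to the route at 16.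

Third, step 6. Ionisation of the crowded mixed ketal may cleave the tertiary C–O bond, losing the whole acetone unit, and not the methoxy group. The fallback makes the enol ether by carbonyl methylenation. It sets out from 8: Ac2O with catalytic Me3SiOTf (CH2Cl2, −40 °C) should give (3S,4R,7S)-4-bromo-1-cyano-3,7-dimethyl-7-[(triethylsilyl)oxy]non-8-en-3-yl acetate F5. Tebbe methylenation of the ester carbonyl (Cp2Ti(CH2)(Cl)AlMe2, pyridine, THF, −40 to 0 °C, kept cold to spare the nitrile) returns to the route at 11.

**Further compounds**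

F1 | step 7 | (4S,5R,8S)-5-bromo-4,8-dimethyl-4-(prop-1-en-2-yloxy)-8-[(triethylsilyl)oxy]dec-9-enal | C=C[C@@](C)(O[Si](CC)(CC)CC)CC[C@@H](Br)[C@](OC(C)=C)(C)CCC=O
F2 | step 7 | (6S)-6-{(1R,4S)-1-bromo-4-methyl-4-[(triethylsilyl)oxy]hex-5-en-1-yl}-2,2,6-trimethyloxan-3-ol (either carbinol epimer) | C=C[C@@](C)(O[Si](CC)(CC)CC)CC[C@@H](Br)[C@]1(C)CCC(O)C(C)(C)O1
F3 | step 7 | (6S)-6-{(1R,4S)-1-bromo-4-methyl-4-[(triethylsilyl)oxy]hex-5-en-1-yl}-2,2,6-trimethyloxan-3-one | C=C[C@@](C)(O[Si](CC)(CC)CC)CC[C@@H](Br)[C@]1(C)CCC(=O)C(C)(C)O1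
F4 | step 8 | (3S,6R)-6-bromo-6-[(2S)-5-bromo-2,6,6-trimethyl-3,6-dihydro-2H-pyran-2-yl]-3-methylhex-1-en-3-ol | C=C[C@@](C)(O)CC[C@@H](Br)[C@]1(C)CC=C(Br)C(C)(C)O1
F5 | step 6 | (3S,4R,7S)-4-bromo-1-cyano-3,7-dimethyl-7-[(triethylsilyl)oxy]non-8-en-3-yl acetate | C=C[C@@](C)(O[Si](CC)(CC)CC)CC[C@@H](Br)[C@](OC(C)=O)(C)CCC#N
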